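**Plan**
- Retrosynthetic cuts: the C6–prenyl bond of the dearomatised chromanone, the C6–CH2 bond that joins core and cyclobutane, the pyranone ring (aryl–acyl C–C and O–CMe2), the side-chain centre on C8 (masked as a dihydrocoumarin lactone), and in the four-membered ring the bond between the isopropenyl-bearing CH and CMe2.
- Enabling feature: in the cyclobutane the CH that carries isopropenyl lies between CMe2 and the CH that carries the CH2 link. It is therefore the carbene carbon of 2-diazo-5,5-dimethylcyclopentanone 9, whose quaternary carbon migrates (Wolff ring contraction); the extruded ester carbon becomes the isopropenyl carbon.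
- Cyclobutane branch, forward: cyclopentanone 1 → enone → asymmetric vinylation → diazoketone 9 → cyclobutane ester 12 → aldehyde 17.
- Core branch, forward: phloroglucinol → coumarin ring (Pechmann) → dihydrocoumarin → pyranone ring → phenol 26; union by reductive C6-alkylation, then ester opening and dearomative C6-prenylation.
- Stereochemistry: the cyclobutane CH(CH2) comes from the Rh/(R)-BINAP vinylation and its neighbour from trans equilibration; the side-chain centre from copper hydride reduction of the coumarin; the quaternary C6 from ligand-controlled palladium allylation.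

Key step: step 6

Assumption: the sense of induction of (S)-DTBM-SEGPHOS in step 13 and of the (S,S)-DACH-phenyl Trost ligand in step 17 is taken by analogy with related substrates; if the first run shows the opposite sense, the mirror-image ligand is used with nothing else changed.

**Route**

Step 1
Reactants: 1 2,2-dimethylcyclopentan-1-one
Product: 2 5,5-dimethylcyclopent-2-en-1-one
Conditions: IBX (2 equiv), DMSO/PhF, 70 °C
Reagents that add atoms: none
Why: IBX α,β-dehydrogenation of a ketone through its enol; only C5 of 1 carries α-hydrogens, so a single enone can form.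

Step 2
Reactants: 2 5,5-dimethylcyclopent-2-en-1-one; 3 potassium vinyltrifluoroborate
Product: 4 (4R)-4-ethenyl-2,2-dimethylcyclopentan-1-one
Conditions: [Rh(cod)2]PF6 (3 mol%), (R)-BINAP (3.3 mol%), toluene/H2O 4:1, 100 °C
Reagents that add atoms: none
Why: Hayashi–Miyaura-type rhodium-catalysed asymmetric 1,4-addition of an alkenyltrifluoroborate; the (R)-BINAP–rhodium vinyl species should add to the enone face that gives the (R)-configured β-carbon, following the model in which (S)-BINAP gives (S)-adducts of 2-cyclopentenone.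

Step 3
Reactants: 4 (4R)-4-ethenyl-2,2-dimethylcyclopentan-1-one
Product: 6 (4R)-4-(hydroxymethyl)-2,2-dimethylcyclopentan-1-one, via keto aldehyde 5 (not isolated)
Conditions: O3, CH2Cl2, −78 °C; PPh3, −78 → 0 °C; then NaBH(OAc)3, 0 °C
Reagents that add atoms: ozone, [O-][O+]=O
Why: Ozonolysis cleaves the vinyl group to the aldehyde, which NaBH(OAc)3 reduces at once and chemoselectively beside the hindered ketone next to CMe2; cold, base-free handling should keep the centre α to the transient aldehyde intact.

Step 4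
Reactants: 6 (4R)-4-(hydroxymethyl)-2,2-dimethylcyclopentan-1-one
Product: 7 (4R)-4-({[tert-butyl(dimethyl)silyl]oxy}methyl)-2,2-dimethylcyclopentan-1-one
Conditions: TBSCl, imidazole, CH2Cl2, 0 °C → rt
Reagents that add atoms: tert-butyldimethylsilyl chloride, CC(C)(C)[Si](C)(C)Cl
Why: Standard silylation of a primary alcohol; the silyl ether keeps the oxygen from trapping the ketene of step 6 as a cis-fused lactone.

Step 5
Reactants: 7 (4R)-4-({[tert-butyl(dimethyl)silyl]oxy}methyl)-2,2-dimethylcyclopentan-1-one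
Product: 9 (3R)-3-({[tert-butyl(dimethyl)silyl]oxy}methyl)-2-diazo-5,5-dimethylcyclopentan-1-one, via trifluoroacetyl ketone 8 (not isolated)
Conditions: LiN(SiMe3)2, THF, −78 °C; CF3CO2CH2CF3; aq. HCl work-up; then MsN3, Et3N, H2O, MeCN, rt
Reagents that add atoms: methanesulfonyl azide, CS(=O)(=O)N=[N+]=[N-] (2,2,2-trifluoroethyl trifluoroacetate, O=C(OCC(F)(F)F)C(F)(F)F, supplies the trifluoroacetyl group of 8 only)
Why: Danheiser's detrifluoroacetylative diazo transfer (Regitz type): Claisen trifluoroacetylation can occur only at the single enolisable α-carbon, and the sulfonyl azide then exchanges the trifluoroacetyl group for N2 without touching the β-stereocentre.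

Step 6
Reactants: 9 (3R)-3-({[tert-butyl(dimethyl)silyl]oxy}methyl)-2-diazo-5,5-dimethylcyclopentan-1-one
Product: 12 methyl (1S,2R)-2-({[tert-butyl(dimethyl)silyl]oxy}methyl)-4,4-dimethylcyclobutane-1-carboxylate (trans), via ketene 10 (not isolated), via cis ester 11 (not isolated)
Conditions: hν (medium-pressure Hg lamp, Pyrex filter), MeOH, 0 °C; then NaOMe (0.3 equiv), MeOH, 50 °C
Reagents that add atoms: methanol, CO
Why: Excitation of the ring-locked s-cis α-diazoketone expels N2 while the quaternary CMe2 carbon shifts from the carbonyl carbon to the diazo carbon, giving ketene 10, which methanol traps as the ester (Wolff rearrangement). The closest known reaction type is the photochemical Wolff ring contraction of 2-diazocyclopentanones and of 16-diazo-17-keto steroids (quaternary C13 migrating) to cyclobutanecarboxylic acid derivatives. The four-membered ring is closed by ring contraction, not by cyclisation of a chain: the 1,2-alkyl shift makes the CH–CMe2 bond and extrudes the former carbonyl carbon as the exocyclic ester carbon. The CH2OSi-bearing centre from step 2 is a spectator; the new ester-bearing centre forms on protonation of the ketene adduct, probably cis-enriched, and is then set by NaOMe equilibration to the trans isomer, in which the ester avoids the cis CH2OSi group. The step needs rearrangement to outrun 1,2-hydride shift to an enone and C–H insertion; the enforced s-cis geometry and direct metal-free photolysis in methanol should secure this, and migration is regiospecific because CMe2 is the only substituent on the carbonyl carbon.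

Step 7
Reactants: 12 methyl (1S,2R)-2-({[tert-butyl(dimethyl)silyl]oxy}methyl)-4,4-dimethylcyclobutane-1-carboxylate
Product: 14 1-[(1S,2R)-2-({[tert-butyl(dimethyl)silyl]oxy}methyl)-4,4-dimethylcyclobutyl]ethan-1-one, via Weinreb amide 13 (not isolated)
Conditions: MeNHOMe·HCl, iPrMgCl, THF, −20 → 0 °C; then MeMgBr, 0 °C → rt; aq. NH4Cl
Reagents that add atoms: methylmagnesium bromide, C[Mg]Br
Why: Weinreb ketone synthesis: the magnesium amide of N,O-dimethylhydroxylamine turns the ester into the N-methoxy-N-methylamide, whose chelated adduct with MeMgBr stops at the ketone; any epimerisation α to the carbonyl returns the favoured trans isomer.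

Step 8
Reactants: 14 1-[(1S,2R)-2-({[tert-butyl(dimethyl)silyl]oxy}methyl)-4,4-dimethylcyclobutyl]ethan-1-one
Product: 15 tert-butyl{[(1R,2R)-3,3-dimethyl-2-(prop-1-en-2-yl)cyclobutyl]methoxy}dimethylsilane
Conditions: Ph3PCH3Br, KOtBu, THF, 0 °C → rt
Reagents that add atoms: methyltriphenylphosphonium bromide, C[P+](c1ccccc1)(c1ccccc1)c1ccccc1.[Br-]
Why: Wittig methylenation of a cyclobutyl methyl ketone gives the isopropenyl group with no cationic intermediate, so cyclobutylcarbinyl ring expansion and isopropylidene formation are avoided.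

Step 9
Reactants: 15 tert-butyl{[(1R,2R)-3,3-dimethyl-2-(prop-1-en-2-yl)cyclobutyl]methoxy}dimethylsilane
Product: 16 [(1R,2R)-3,3-dimethyl-2-(prop-1-en-2-yl)cyclobutyl]methanol
Conditions: Bu4NF, THF, 0 °C → rt
Reagents that add atoms: none
Why: Fluoride cleavage of the silyl ether under non-acidic conditions that leave the isopropenyl cyclobutane untouched.

Step 10
Reactants: 16 [(1R,2R)-3,3-dimethyl-2-(prop-1-en-2-yl)cyclobutyl]methanol
Product: 17 (1R,2R)-3,3-dimethyl-2-(prop-1-en-2-yl)cyclobutane-1-carbaldehyde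
Conditions: Dess–Martin periodinane, CH2Cl2, 0 °C → rt
Reagents that add atoms: none
Why: Dess–Martin oxidation of a primary alcohol stops at the aldehyde; the α-centre already has the thermodynamically favoured trans arrangement.

Step 11
Reactants: 18 phloroglucinol; 19 ethyl 3-oxohexanoate
Product: 20 5,7-dihydroxy-4-propyl-2H-chromen-2-one
Conditions: conc. H2SO4, 0 °C → rt
Reagents that add atoms: none
Why: Pechmann condensation; the threefold symmetry of phloroglucinol allows only one coumarin, with the propyl group at C4.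

Step 12
Reactants: 20 5,7-dihydroxy-4-propyl-2H-chromen-2-one
Product: 21 5-hydroxy-7-methoxy-4-propyl-2H-chromen-2-one
Conditions: MeI (1.05 equiv), K2CO3 (1.1 equiv), acetone, rt
Reagents that add atoms: iodomethane, CI
Why: Williamson etherification should favour the 7-hydroxyl, which is the more acidic (conjugated through the pyranone to the lactone carbonyl) and unhindered, while the 5-hydroxyl is shielded by the peri propyl group.

Step 13
Reactants: 21 5-hydroxy-7-methoxy-4-propyl-2H-chromen-2-one
Product: 23 (4R)-5-hydroxy-7-methoxy-4-propyl-3,4-dihydro-2H-chromen-2-one, via silyl ether 22 (not isolated)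
Conditions: Cu(OAc)2·H2O (3 mol%), (S)-DTBM-SEGPHOS (3 mol%), (EtO)2MeSiH (3 equiv), t-BuOH (1.2 equiv), toluene, 0 °C → rt; then aq. NH4F
Reagents that add atoms: none
Why: Copper hydride asymmetric conjugate reduction of a coumarin (Buchwald/Lipshutz type): the ligated copper hydride delivers hydride to one face of C4 and so sets the side-chain centre, the phenol riding through as its silyl ether until the fluoride work-up.

Step 14
Reactants: 23 (4R)-5-hydroxy-7-methoxy-4-propyl-3,4-dihydro-2H-chromen-2-one; 24 3-methylbut-2-enoic acid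
Product: 25 (10R)-5-methoxy-2,2-dimethyl-10-propyl-2,3,9,10-tetrahydro-4H,8H-pyrano[2,3-f]chromene-4,8-dione
Conditions: Eaton's reagent (P2O5 in MeSO3H), 60 °C
Reagents that add atoms: none
Why: Friedel–Crafts acylation (through the aryl ester and Fries shift) at the carbon ortho to the free hydroxyl, then oxa-Michael closure of that hydroxyl onto the dimethylacryloyl group; because the other flanking oxygen is a methyl ether, the pyranone oxygen can end only on the carbon next to the side chain.

Step 15
Reactants: 25 (10R)-5-methoxy-2,2-dimethyl-10-propyl-2,3,9,10-tetrahydro-4H,8H-pyrano[2,3-f]chromene-4,8-dione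
Product: 26 (10R)-5-hydroxy-2,2-dimethyl-10-propyl-2,3,9,10-tetrahydro-4H,8H-pyrano[2,3-f]chromene-4,8-dione
Conditions: BCl3 (2.5 equiv), CH2Cl2, −78 → 0 °C; H2O
Reagents that add atoms: none
Why: Chelation-controlled Lewis acid cleavage of the methyl ether peri to the pyranone carbonyl; this is done before the acid-sensitive cyclobutane enters the molecule.

Step 16
Reactants: 26 (10R)-5-hydroxy-2,2-dimethyl-10-propyl-2,3,9,10-tetrahydro-4H,8H-pyrano[2,3-f]chromene-4,8-dione; 17 (1R,2R)-3,3-dimethyl-2-(prop-1-en-2-yl)cyclobutane-1-carbaldehyde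
Product: 29 methyl (3R)-3-[6-{[(1S,2R)-3,3-dimethyl-2-(prop-1-en-2-yl)cyclobutyl]methyl}-5,7-dihydroxy-2,2-dimethyl-4-oxo-3,4-dihydro-2H-chromen-8-yl]hexanoate, via ring-opened methyl ester 27 (not isolated), via ortho-quinone methide 28 (not isolated)
Conditions: NaOMe (1.1 equiv), MeOH, 0 °C; AcOH (1.1 equiv); then 17 (1.2 equiv), L-proline (20 mol%), Hantzsch ester (1.3 equiv), MeOH/CH2Cl2, rt
Reagents that add atoms: sodium methoxide, C[O-].[Na+]
Why: Methanolysis of the aryl lactone frees the 7-hydroxyl, and the resulting 5,7-dihydroxychromanone undergoes three-component reductive alkylation (proline-mediated Knoevenagel condensation to the quinone methide, then Hantzsch ester conjugate reduction) at C6, its only free ring carbon; the two cyclobutane centres are not involved, and the aldehyde α-centre can only relax to trans.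

Step 17
Reactants: 29 methyl (3R)-3-[6-{[(1S,2R)-3,3-dimethyl-2-(prop-1-en-2-yl)cyclobutyl]methyl}-5,7-dihydroxy-2,2-dimethyl-4-oxo-3,4-dihydro-2H-chromen-8-yl]hexanoate; 30 3-methylbut-2-en-1-yl acetate (prenyl acetate)
Product: 32 (3R)-3-[(6R)-6-{[(1S,2R)-3,3-dimethyl-2-(prop-1-en-2-yl)cyclobutyl]methyl}-5-hydroxy-2,2-dimethyl-6-(3-methylbut-2-en-1-yl)-4,7-dioxo-3,4,6,7-tetrahydro-2H-chromen-8-yl]hexanoic acid, via hydroxy acid salt 31 (not isolated)
Conditions: Bu4NOH (2.2 equiv, aq.), degassed THF, 0 °C → rt; then Pd2(dba)3·CHCl3 (2.5 mol%), (S,S)-DACH-phenyl Trost ligand (7.5 mol%), 30 (1.05 equiv), 0 °C; 1 M HCl to pH 3 at 0 °C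
Reagents that add atoms: tetrabutylammonium hydroxide, CCCC[N+](CCCC)(CCCC)CCCC.[OH-]
Why: Proposed new method: hydroxide opens the ester (or any re-formed lactone) to the carboxylate and ionises the 7-hydroxyl, zerovalent palladium ionises prenyl acetate to a π-prenyl complex in the chiral pocket, and C6 of the ammonium phloroglucinolate (flanked by two oxygens, carrying only a primary CH2 group, whereas C8 carries a secondary alkyl group) attacks the unsubstituted allyl terminus to give the linear prenyl group and the quaternary centre, the ligand choosing the ring face, while O-prenyl ethers and prenyl carboxylate re-ionise under palladium so that only the irreversible C–C bond accumulates; the closest known reaction types are the palladium-catalysed asymmetric allylic dearomatisation of 2-naphthols with Trost-type ligands and the Tsuji–Trost dearomative allylation of acylphloroglucinols.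

**Compound list**

1 | 2,2-dimethylcyclopentan-1-one | CC1(C)CCCC1=O | starting material
2 | 5,5-dimethylcyclopent-2-en-1-one | CC1(C)CC=CC1=O | intermediate
3 | potassium vinyltrifluoroborate | C=C[B-](F)(F)F.[K+] | starting material
4 | (4R)-4-ethenyl-2,2-dimethylcyclopentan-1-one | O=C1C(C)(C)C[C@@H](C=C)C1 | intermediate
5 | (1R)-3,3-dimethyl-4-oxocyclopentane-1-carbaldehyde | O=C1C(C)(C)C[C@@H](C=O)C1 | intermediate
6 | (4R)-4-(hydroxymethyl)-2,2-dimethylcyclopentan-1-one | O=C1C(C)(C)C[C@@H](CO)C1 | intermediate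
7 | (4R)-4-({[tert-butyl(dimethyl)silyl]oxy}methyl)-2,2-dimethylcyclopentan-1-one | O=C1C(C)(C)C[C@@H](CO[Si](C)(C)C(C)(C)C)C1 | intermediate
8 | (3R)-3-({[tert-butyl(dimethyl)silyl]oxy}methyl)-5,5-dimethyl-2-(trifluoroacetyl)cyclopentan-1-one (C2 epimers and enol) | O=C(C1C(=O)C(C)(C)C[C@H]1CO[Si](C)(C)C(C)(C)C)C(F)(F)F | intermediate
9 | (3R)-3-({[tert-butyl(dimethyl)silyl]oxy}methyl)-2-diazo-5,5-dimethylcyclopentan-1-one | [N-]=[N+]=C1C(=O)C(C)(C)C[C@H]1CO[Si](C)(C)C(C)(C)C | intermediate
10 | [(2R)-2-({[tert-butyl(dimethyl)silyl]oxy}methyl)-4,4-dimethylcyclobutylidene]methanone (ketene) | O=C=C1[C@H](CO[Si](C)(C)C(C)(C)C)CC1(C)C | intermediate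
11 | methyl (1R,2R)-2-({[tert-butyl(dimethyl)silyl]oxy}methyl)-4,4-dimethylcyclobutane-1-carboxylate (cis) | COC(=O)[C@@H]1[C@H](CO[Si](C)(C)C(C)(C)C)CC1(C)C | intermediate
12 | methyl (1S,2R)-2-({[tert-butyl(dimethyl)silyl]oxy}methyl)-4,4-dimethylcyclobutane-1-carboxylate (trans) | COC(=O)[C@H]1[C@H](CO[Si](C)(C)C(C)(C)C)CC1(C)C | intermediate
13 | (1S,2R)-2-({[tert-butyl(dimethyl)silyl]oxy}methyl)-N-methoxy-N,4,4-trimethylcyclobutane-1-carboxamide | CON(C)C(=O)[C@H]1[C@H](CO[Si](C)(C)C(C)(C)C)CC1(C)C | intermediate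
14 | 1-[(1S,2R)-2-({[tert-butyl(dimethyl)silyl]oxy}methyl)-4,4-dimethylcyclobutyl]ethan-1-one | CC(=O)[C@H]1[C@H](CO[Si](C)(C)C(C)(C)C)CC1(C)C | intermediate
15 | tert-butyl{[(1R,2R)-3,3-dimethyl-2-(prop-1-en-2-yl)cyclobutyl]methoxy}dimethylsilane | C=C(C)[C@H]1[C@H](CO[Si](C)(C)C(C)(C)C)CC1(C)C | intermediate
16 | [(1R,2R)-3,3-dimethyl-2-(prop-1-en-2-yl)cyclobutyl]methanol | C=C(C)[C@H]1[C@H](CO)CC1(C)C | intermediate
17 | (1R,2R)-3,3-dimethyl-2-(prop-1-en-2-yl)cyclobutane-1-carbaldehyde | C=C(C)[C@H]1[C@H](C=O)CC1(C)C | intermediate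
18 | phloroglucinol (benzene-1,3,5-triol) | Oc1cc(O)cc(O)c1 | starting material
19 | ethyl 3-oxohexanoate | CCCC(=O)CC(=O)OCC | starting material
20 | 5,7-dihydroxy-4-propyl-2H-chromen-2-one | CCCC1=CC(=O)Oc2cc(O)cc(O)c12 | intermediate
21 | 5-hydroxy-7-methoxy-4-propyl-2H-chromen-2-one | CCCC1=CC(=O)Oc2cc(OC)cc(O)c12 | intermediate
22 | (4R)-5-{[diethoxy(methyl)silyl]oxy}-7-methoxy-4-propyl-3,4-dihydro-2H-chromen-2-one | CCC[C@@H]1CC(=O)Oc2cc(OC)cc(O[Si](C)(OCC)OCC)c12 | intermediate
23 | (4R)-5-hydroxy-7-methoxy-4-propyl-3,4-dihydro-2H-chromen-2-one | CCC[C@@H]1CC(=O)Oc2cc(OC)cc(O)c12 | intermediate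
24 | 3-methylbut-2-enoic acid | CC(C)=CC(=O)O | starting material
25 | (10R)-5-methoxy-2,2-dimethyl-10-propyl-2,3,9,10-tetrahydro-4H,8H-pyrano[2,3-f]chromene-4,8-dione | COc1cc2OC(=O)C[C@@H](CCC)c2c3OC(C)(C)CC(=O)c13 | intermediate
26 | (10R)-5-hydroxy-2,2-dimethyl-10-propyl-2,3,9,10-tetrahydro-4H,8H-pyrano[2,3-f]chromene-4,8-dione | Oc1cc2OC(=O)C[C@@H](CCC)c2c3OC(C)(C)CC(=O)c13 | intermediate
27 | methyl (3R)-3-(5,7-dihydroxy-2,2-dimethyl-4-oxo-3,4-dihydro-2H-chromen-8-yl)hexanoate | CCC[C@H](CC(=O)OC)c1c(O)cc(O)c2c1OC(C)(C)CC2=O | intermediate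
28 | methyl (3R)-3-[6-{[(1S,2R)-3,3-dimethyl-2-(prop-1-en-2-yl)cyclobutyl]methylidene}-5-hydroxy-2,2-dimethyl-4,7-dioxo-3,4,6,7-tetrahydro-2H-chromen-8-yl]hexanoate (ortho-quinone methide, alkene geometry open) | CCC[C@H](CC(=O)OC)C1=C2OC(C)(C)CC(=O)C2=C(O)C(=C[C@@H]3CC(C)(C)[C@H]3C(C)=C)C1=O | intermediate
29 | methyl (3R)-3-[6-{[(1S,2R)-3,3-dimethyl-2-(prop-1-en-2-yl)cyclobutyl]methyl}-5,7-dihydroxy-2,2-dimethyl-4-oxo-3,4-dihydro-2H-chromen-8-yl]hexanoate | CCC[C@H](CC(=O)OC)c1c(O)c(C[C@@H]2CC(C)(C)[C@H]2C(C)=C)c(O)c2c1OC(C)(C)CC2=O | intermediate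
30 | 3-methylbut-2-en-1-yl acetate | CC(C)=CCOC(C)=O | starting material
31 | (3R)-3-[6-{[(1S,2R)-3,3-dimethyl-2-(prop-1-en-2-yl)cyclobutyl]methyl}-5,7-dihydroxy-2,2-dimethyl-4-oxo-3,4-dihydro-2H-chromen-8-yl]hexanoic acid (present as its bis(tetrabutylammonium) salt) | CCC[C@H](CC(=O)O)c1c(O)c(C[C@@H]2CC(C)(C)[C@H]2C(C)=C)c(O)c2c1OC(C)(C)CC2=O | intermediate
32 | (3R)-3-[(6R)-6-{[(1S,2R)-3,3-dimethyl-2-(prop-1-en-2-yl)cyclobutyl]methyl}-5-hydroxy-2,2-dimethyl-6-(3-methylbut-2-en-1-yl)-4,7-dioxo-3,4,6,7-tetrahydro-2H-chromen-8-yl]hexanoic acid | C=C(C)[C@H]1[C@H](C[C@]2(CC=C(C)C)C(=O)C([C@H](CCC)CC(=O)O)=C3OC(C)(C)CC(=O)C3=C2O)CC1(C)C | target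

**Step count and risks**

Total step count: 17. Longest linear sequence: 12 steps (steps 1–10, then 16 and 17); the core branch contributes steps 11–15.

Steps most likely to fail:

Step 17. Facial discrimination at C6 may be poor because both flanks of the reacting carbon are oxygen-bearing; the prenyl group may also go to C8 or add twice, and the aqueous medium may slow ionisation of the acetate. The fallback sets out from 29 and gives up catalyst control. Treatment with aqueous KOH at 0 °C opens the ester to the salt of 31, and prenyl bromide then effects the classical base-mediated dearomative C-prenylation of an acylphloroglucinol. This should give 32 together with its C6 epimer, (3R)-3-[(6S)-6-{[(1S,2R)-3,3-dimethyl-2-(prop-1-en-2-yl)cyclobutyl]methyl}-5-hydroxy-2,2-dimethyl-6-(3-methylbut-2-en-1-yl)-4,7-dioxo-3,4,6,7-tetrahydro-2H-chromen-8-yl]hexanoic acid F1, and the two acids are separated by preparative HPLC. The fallback comes back to the route at 32.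

Step 16. Condensation of the hindered α-branched aldehyde with the chromanone may be slow, and the quinone methide may tautomerise to a styrene or add a second phenol before hydride arrives. The fallback replaces the condensation by a Negishi sp3–sp2 coupling. It sets out from alcohol 16, which with I2, PPh3 and imidazole gives (1R,2R)-1-(iodomethyl)-3,3-dimethyl-2-(prop-1-en-2-yl)cyclobutane F2; zinc dust with LiCl in THF converts this into {[(1R,2R)-3,3-dimethyl-2-(prop-1-en-2-yl)cyclobutyl]methyl}zinc iodide F3. In parallel, phenol 26 is iodinated with N-iodosuccinimide at its only free ring carbon to give (10R)-5-hydroxy-6-iodo-2,2-dimethyl-10-propyl-2,3,9,10-tetrahydro-4H,8H-pyrano[2,3-f]chromene-4,8-dione F4. Coupling of F4 with excess F3 under Pd(OAc)2/CPhos in THF gives the lactone (10R)-6-{[(1S,2R)-3,3-dimethyl-2-(prop-1-en-2-yl)cyclobutyl]methyl}-5-hydroxy-2,2-dimethyl-10-propyl-2,3,9,10-tetrahydro-4H,8H-pyrano[2,3-f]chromene-4,8-dione F5. The hydroxide of step 17 opens this lactone, so the fallback comes back to the route at 31.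

Step 13. The peri phenol (or its silyl ether) may slow or misdirect hydride delivery, so that enantioselectivity is low or the sense is wrong. The fallback sets out from 21 and uses resolution in place of asymmetric catalysis. Hydrogenation over Pd/C gives racemic 5-hydroxy-7-methoxy-4-propyl-3,4-dihydro-2H-chromen-2-one F6. (R)-1-Phenylethylamine opens the lactone to two diastereomeric hydroxy amides; the one with the (3R) side chain, (3R)-3-(2,6-dihydroxy-4-methoxyphenyl)-N-[(1R)-1-phenylethyl]hexanamide F7, is separated by crystallisation or chromatography. Heating F7 in aqueous HCl/dioxane hydrolyses the amide and re-closes the lactone; either phenol gives the same product because the aryl ring of F7 is symmetric. The fallback comes back to the route at 23.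

Further compounds
F1 | step 17 | (3R)-3-[(6S)-6-{[(1S,2R)-3,3-dimethyl-2-(prop-1-en-2-yl)cyclobutyl]methyl}-5-hydroxy-2,2-dimethyl-6-(3-methylbut-2-en-1-yl)-4,7-dioxo-3,4,6,7-tetrahydro-2H-chromen-8-yl]hexanoic acid | C=C(C)[C@H]1[C@H](C[C@@]2(CC=C(C)C)C(=O)C([C@H](CCC)CC(=O)O)=C3OC(C)(C)CC(=O)C3=C2O)CC1(C)C
F2 | step 16 | (1R,2R)-1-(iodomethyl)-3,3-dimethyl-2-(prop-1-en-2-yl)cyclobutane | C=C(C)[C@H]1[C@H](CI)CC1(C)C
F3 | step 16 | {[(1R,2R)-3,3-dimethyl-2-(prop-1-en-2-yl)cyclobutyl]methyl}zinc iodide | C=C(C)[C@H]1[C@H](C[Zn]I)CC1(C)C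
F4 | step 16 | (10R)-5-hydroxy-6-iodo-2,2-dimethyl-10-propyl-2,3,9,10-tetrahydro-4H,8H-pyrano[2,3-f]chromene-4,8-dione | Oc1c(I)c2OC(=O)C[C@@H](CCC)c2c3OC(C)(C)CC(=O)c13
F5 | step 16 | (10R)-6-{[(1S,2R)-3,3-dimethyl-2-(prop-1-en-2-yl)cyclobutyl]methyl}-5-hydroxy-2,2-dimethyl-10-propyl-2,3,9,10-tetrahydro-4H,8H-pyrano[2,3-f]chromene-4,8-dione | Oc1c(C[C@@H]2CC(C)(C)[C@H]2C(C)=C)c2OC(=O)C[C@@H](CCC)c2c3OC(C)(C)CC(=O)c13
F6 | step 13 | racemic 5-hydroxy-7-methoxy-4-propyl-3,4-dihydro-2H-chromen-2-one | CCCC1CC(=O)Oc2cc(OC)cc(O)c12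
F7 | step 13 | (3R)-3-(2,6-dihydroxy-4-methoxyphenyl)-N-[(1R)-1-phenylethyl]hexanamide | CCC[C@H](CC(=O)N[C@H](C)c1ccccc1)c1c(O)cc(OC)cc1O
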